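**Plan**
1. Retrosynthesis: after desilylation, the side chain is cut at the sp3–sp2 bond between the alkene CH and the CH2 two atoms away from C2 (Negishi coupling), giving chromene iodide 10 and iodoalkenyl butenolide 25. In 10 the pyran bonds C3–C4 and O1–C2 are cut together, back to salicylaldehyde 3 and 3-methylbut-2-enal 4. In 25 the butenolide C3=C4 bond (ring-closing metathesis) and the ester C–O bond are cut.
2. Enabling feature: C2 of the pyran ring is an oxygen-bearing quaternary carbon whose carbon neighbours (ring C3, the 2-methyl, the first chain CH2) are those of the β-carbon of 4, while O1 and C4 sit on the adjacent arene carbons C8a and C4a as phenol and formyl group. C3–C4 is therefore a vinylogous aldol bond and O1–C2 an oxa-Michael bond once the second chain carbon is an aldehyde.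
3. Forward order: arene 3, then the pyran ring in one domino step (held as a temporary lactol bridge C4–O–CH(OH)–CH2–C2), then reduction, dehydration to the C3=C4 alkene and iodide 10. The butenolide ring is made separately by metathesis; union of 10 and 25 and desilylation follow.
4. Stereochemistry: C2 (R) from the (S)-diarylprolinol silyl ether catalyst of the domino step; butenolide C5 (R) from (R)-epichlorohydrin; the (E)-trisubstituted alkene from syn-carboalumination. The C4 and lactol stereocentres are temporary.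

Key step: step 3

Remark: 2H-chromenes racemise by thermal or photochemical ring opening to the vinyl ortho-quinone methide, so everything after step 5 is run at or below 50 °C with exclusion of light.

**Route**

Step 1
Reactants: 1 2-methylbenzene-1,4-diol
Product: 2 2-methyl-4-[(triisopropylsilyl)oxy]phenol
Conditions: i-Pr3SiCl (1.0 equiv), imidazole, DMF, 0 °C
Reagents that add atoms: chlorotriisopropylsilane, CC(C)[Si](Cl)(C(C)C)C(C)C
Why: Silyl ether formation at a phenol; the hydroxyl without an ortho substituent should react first with the bulky silyl chloride, and the minor regioisomer and bis-silyl ether are removed by chromatography.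

Step 2
Reactants: 2 2-methyl-4-[(triisopropylsilyl)oxy]phenol
Product: 3 2-hydroxy-3-methyl-5-[(triisopropylsilyl)oxy]benzaldehyde
Conditions: MgCl2, Et3N, (CH2O)n, MeCN, reflux
Reagents that add atoms: formaldehyde (as paraformaldehyde), C=O
Why: Magnesium phenoxide-directed ortho-formylation (Casnati–Skattebøl reaction), for which only one ortho position of the free phenol is open and which aryl silyl ethers survive.

Step 3
Reactants: 3 2-hydroxy-3-methyl-5-[(triisopropylsilyl)oxy]benzaldehyde; 4 3-methylbut-2-enal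
Product: 6 (2S,6S)-2,10-dimethyl-8-[(triisopropylsilyl)oxy]-3,4-dihydro-2H,6H-2,6-methano-1,5-benzodioxocin-4-ol (bridged lactol; anomers at C4 of this name), via hydroxy aldehyde 5 (not isolated)
Conditions: 4 (2 equiv, slow addition), (S)-2-{bis[3,5-bis(trifluoromethyl)phenyl][(trimethylsilyl)oxy]methyl}pyrrolidine (20 mol%), PhCO2H (20 mol%), toluene, rt
Reagents that add atoms: none
Why: The amine condenses with 4 to the iminium ion and, by loss of a γ-proton, the s-trans dienamine, whose terminal CH2 adds to the formyl carbon of 3 (vinylogous aldol, forms C3–C4) and regenerates an α,β-unsaturated iminium ion; the phenol oxygen then adds to the β-carbon (oxa-Michael, forms O1–C2), and hydrolysis releases δ-hydroxy aldehyde 5, which closes to lactol 6. The closest known reaction type is the secondary-amine-catalysed domino reaction of salicylaldehydes with enals, which for β-methyl enals runs through the dienamine as vinylogous aldol/oxa-Michael/lactolization and has been used for 2-methyl-2-alkylchromans. The pyran ring closes 6-exo-trig (the enal C=C stays outside the forming ring), and the helper lactol ring closes 6-exo-trig by addition of the C4 hydroxyl to the aldehyde C=O. C2 is set by the catalyst: by precedent, the (S)-catalyst gives the arrangement that is 2R in the target (2S by CIP in 5 and 6, where the substituent ranks differ); C4 and the anomeric carbon need no separate control, since only the cis isomer lactolizes and both centres are removed later. The step needs γ- over α-reactivity of the dienamine and ring closure before dehydration of the aldol: the β,β-disubstitution of 4 disfavours direct oxa-Michael/α-aldol condensation, the ortho hydroxyl activates the aldehyde by hydrogen bonding, and capture as the bridged lactol protects the β-aryloxy aldehyde from retro-oxa-Michael racemisation.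

Step 4
Reactants: 6 bridged lactol
Product: 7 (2R,4S)-2-(2-hydroxyethyl)-2,8-dimethyl-6-[(triisopropylsilyl)oxy]-3,4-dihydro-2H-chromen-4-ol
Conditions: NaBH4, MeOH, 0 °C
Reagents that add atoms: none
Why: Hydride reduction of the lactol through its open hydroxy aldehyde form, which at 0 °C should outrun retro-oxa-Michael cleavage and leaves the aryl silyl ether intact.

Step 5
Reactants: 7 (2R,4S)-2-(2-hydroxyethyl)-2,8-dimethyl-6-[(triisopropylsilyl)oxy]-3,4-dihydro-2H-chromen-4-ol
Product: 9 2-{(2R)-2,8-dimethyl-6-[(triisopropylsilyl)oxy]-2H-chromen-2-yl}ethyl methanesulfonate, via bis-mesylate 8 (not isolated)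
Conditions: MsCl (2.5 equiv), Et3N, CH2Cl2, −10 °C to rt; then DBU, rt
Reagents that add atoms: methanesulfonyl chloride, CS(=O)(=O)Cl
Why: Sulfonylation of both hydroxyls followed by E1 loss of the benzylic C4 mesylate (cation stabilised by the ring oxygen through the arene) gives the C3=C4 alkene while the primary mesylate stays, and mesylating both oxygens at once keeps the C4 oxygen from closing onto the side chain.

Step 6
Reactants: 9 2-{(2R)-2,8-dimethyl-6-[(triisopropylsilyl)oxy]-2H-chromen-2-yl}ethyl methanesulfonate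
Product: 10 {[(2R)-2-(2-iodoethyl)-2,8-dimethyl-2H-chromen-6-yl]oxy}tri(propan-2-yl)silane
Conditions: NaI, acetone, 50 °C, dark
Reagents that add atoms: sodium iodide, [Na+].[I-]
Why: Finkelstein SN2 exchange at the unhindered primary mesylate.

Step 7
Reactants: 11 (2R)-2-(chloromethyl)oxirane [(R)-epichlorohydrin]; 12 ethynyl(trimethyl)silane
Product: 13 (2R)-1-chloro-5-(trimethylsilyl)pent-4-yn-2-ol
Conditions: 12, n-BuLi, THF, −78 °C; BF3·OEt2; then 11, −78 °C
Reagents that add atoms: none
Why: BF3-promoted opening of the epoxide at its CH2 terminus by the lithium acetylide (Yamaguchi alkynylation) leaves the C–O stereocentre untouched and keeps the chloride.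

Step 8
Reactants: 13 (2R)-1-chloro-5-(trimethylsilyl)pent-4-yn-2-ol
Product: 15 (3R)-6-(trimethylsilyl)hex-1-en-5-yn-3-ol, via epoxide 14 (not isolated)
Conditions: Me3S+ I− (4 equiv), n-BuLi (4 equiv), THF, −10 °C to rt
Reagents that add atoms: trimethylsulfonium iodide, C[S+](C)C.[I-]
Why: The alkoxide closes to the terminal epoxide, which dimethylsulfonium methylide opens at CH2 and converts, by ylide-mediated loss of Me2S, into the one-carbon-homologated allylic alcohol without touching the carbinol stereocentre.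

Step 9
Reactants: 15 (3R)-6-(trimethylsilyl)hex-1-en-5-yn-3-ol
Product: 16 (3R)-hex-1-en-5-yn-3-ol
Conditions: K2CO3 (cat.), MeOH, rt
Reagents that add atoms: none
Why: Base-catalysed methanolysis of the alkynyl C–Si bond.

Step 10
Reactants: 16 (3R)-hex-1-en-5-yn-3-ol
Product: 18 (3R,5E)-6-iodo-5-methylhexa-1,5-dien-3-ol, via alkenylalane 17 (not isolated)
Conditions: AlMe3 (3 equiv), Cp2ZrCl2 (0.25 equiv), CH2Cl2, 0 °C to rt; then I2, THF, −30 °C
Reagents that add atoms: trimethylaluminium, C[Al](C)C; iodine, II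
Why: Zirconium-catalysed carboalumination (Negishi) adds Me and Al syn across the terminal alkyne with Me on the internal carbon, and iodinolysis of the alkenyl–Al bond with retention gives the (E)-iodoalkene.

Step 11
Reactants: 19 triethyl phosphonoacetate; 20 5-bromo-2-methylpent-2-ene
Product: 21 ethyl 2-(diethoxyphosphoryl)-6-methylhept-5-enoate (racemic)
Conditions: NaH, THF/DMF, 0 °C; then 20, 60 °C
Reagents that add atoms: none
Why: SN2 C-alkylation of the stabilised phosphonoacetate anion with a primary bromide.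

Step 12
Reactants: 21 ethyl 2-(diethoxyphosphoryl)-6-methylhept-5-enoate
Product: 22 ethyl 6-methyl-2-methylidenehept-5-enoate
Conditions: aq. CH2O (37%), K2CO3, H2O, rt
Reagents that add atoms: formaldehyde, C=O
Why: Horner–Wadsworth–Emmons olefination with formaldehyde gives the 1,1-disubstituted acrylate.

Step 13
Reactants: 22 ethyl 6-methyl-2-methylidenehept-5-enoate
Product: 23 6-methyl-2-methylidenehept-5-enoic acid
Conditions: LiOH, THF/H2O, rt; then aq. HCl
Reagents that add atoms: lithium hydroxide, [Li+].[OH-]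
Why: Ester saponification, under which neither alkene is touched.

Step 14
Reactants: 18 (3R,5E)-6-iodo-5-methylhexa-1,5-dien-3-ol; 23 6-methyl-2-methylidenehept-5-enoic acid
Product: 24 (3R,5E)-6-iodo-5-methylhexa-1,5-dien-3-yl 6-methyl-2-methylidenehept-5-enoate
Conditions: DCC, DMAP (cat.), CH2Cl2, 0 °C to rt
Reagents that add atoms: none
Why: Steglich esterification of the secondary allylic alcohol, which acylates oxygen and so retains the carbinol configuration.

Step 15
Reactants: 24 (3R,5E)-6-iodo-5-methylhexa-1,5-dien-3-yl 6-methyl-2-methylidenehept-5-enoate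
Product: 25 (5R)-5-[(2E)-3-iodo-2-methylprop-2-en-1-yl]-3-(4-methylpent-3-en-1-yl)furan-2(5H)-one
Conditions: second-generation Grubbs catalyst RuCl2(H2IMes)(PCy3)(=CHPh) (5 mol%), CH2Cl2 (5 mM), 40 °C
Reagents that add atoms: none
Why: Ring-closing metathesis between the monosubstituted allylic alkene and the acrylate methylidene closes the five-membered butenolide, while the trisubstituted alkenes and the hindered iodoalkene are far slower partners.

Step 16
Reactants: 10 {[(2R)-2-(2-iodoethyl)-2,8-dimethyl-2H-chromen-6-yl]oxy}tri(propan-2-yl)silane; 25 (5R)-5-[(2E)-3-iodo-2-methylprop-2-en-1-yl]-3-(4-methylpent-3-en-1-yl)furan-2(5H)-one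
Product: 27 (5R)-5-{(2E)-5-[(2R)-2,8-dimethyl-6-[(triisopropylsilyl)oxy]-2H-chromen-2-yl]-2-methylpent-2-en-1-yl}-3-(4-methylpent-3-en-1-yl)furan-2(5H)-one, via alkylzinc iodide 26 (not isolated)
Conditions: Zn dust (activated with BrCH2CH2Br, Me3SiCl), LiCl, THF, 40 °C; then 25, PdCl2(dppf) (5 mol%), THF, rt, dark
Reagents that add atoms: none
Why: Zinc insertion into the primary C–I bond and Negishi sp3–sp2 cross-coupling (oxidative addition of the alkenyl iodide to zerovalent palladium, transmetalation, reductive elimination) join the fragments with retention of the (E)-alkene, and alkylzinc halides should leave the butenolide and the silyl ether untouched.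

Step 17
Reactants: 27 silyl ether of the target
Product: 28 2'-epi-tuberatolide B, (5R)-5-{(2E)-5-[(2R)-6-hydroxy-2,8-dimethyl-2H-chromen-2-yl]-2-methylpent-2-en-1-yl}-3-(4-methylpent-3-en-1-yl)furan-2(5H)-one
Conditions: Bu4NF, AcOH (1:1), THF, 0 °C
Reagents that add atoms: none
Why: Fluoride cleavage of the aryl silyl ether, buffered with acetic acid so that the γ-proton of the butenolide is not removed.

**Compound list**
1 | 2-methylbenzene-1,4-diol | Cc1cc(O)ccc1O | starting material
2 | 2-methyl-4-[(triisopropylsilyl)oxy]phenol | Cc1cc(O[Si](C(C)C)(C(C)C)C(C)C)ccc1O | intermediate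
3 | 2-hydroxy-3-methyl-5-[(triisopropylsilyl)oxy]benzaldehyde | Cc1cc(O[Si](C(C)C)(C(C)C)C(C)C)cc(C=O)c1O | intermediate
4 | 3-methylbut-2-enal | CC(C)=CC=O | starting material
5 | 2-{(2S,4S)-4-hydroxy-2,8-dimethyl-6-[(triisopropylsilyl)oxy]-3,4-dihydro-2H-chromen-2-yl}acetaldehyde (not isolated) | O=CC[C@]1(C)C[C@H](O)c2cc(O[Si](C(C)C)(C(C)C)C(C)C)cc(C)c2O1 | intermediate
6 | (2S,6S)-2,10-dimethyl-8-[(triisopropylsilyl)oxy]-3,4-dihydro-2H,6H-2,6-methano-1,5-benzodioxocin-4-ol (anomers) | OC1C[C@]2(C)C[C@H](O1)c1cc(O[Si](C(C)C)(C(C)C)C(C)C)cc(C)c1O2 | intermediate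
7 | (2R,4S)-2-(2-hydroxyethyl)-2,8-dimethyl-6-[(triisopropylsilyl)oxy]-3,4-dihydro-2H-chromen-4-ol | OCC[C@]1(C)C[C@H](O)c2cc(O[Si](C(C)C)(C(C)C)C(C)C)cc(C)c2O1 | intermediate
8 | 2-{(2R,4S)-4-[(methanesulfonyl)oxy]-2,8-dimethyl-6-[(triisopropylsilyl)oxy]-3,4-dihydro-2H-chromen-2-yl}ethyl methanesulfonate (not isolated) | CS(=O)(=O)OCC[C@]1(C)C[C@H](OS(C)(=O)=O)c2cc(O[Si](C(C)C)(C(C)C)C(C)C)cc(C)c2O1 | intermediate
9 | 2-{(2R)-2,8-dimethyl-6-[(triisopropylsilyl)oxy]-2H-chromen-2-yl}ethyl methanesulfonate | CS(=O)(=O)OCC[C@]1(C)C=Cc2cc(O[Si](C(C)C)(C(C)C)C(C)C)cc(C)c2O1 | intermediate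
10 | {[(2R)-2-(2-iodoethyl)-2,8-dimethyl-2H-chromen-6-yl]oxy}tri(propan-2-yl)silane | ICC[C@]1(C)C=Cc2cc(O[Si](C(C)C)(C(C)C)C(C)C)cc(C)c2O1 | intermediate
11 | (2R)-2-(chloromethyl)oxirane | ClC[C@H]1CO1 | starting material
12 | ethynyl(trimethyl)silane | C#C[Si](C)(C)C | starting material
13 | (2R)-1-chloro-5-(trimethylsilyl)pent-4-yn-2-ol | ClC[C@@H](CC#C[Si](C)(C)C)O | intermediate
14 | trimethyl{3-[(2R)-oxiran-2-yl]prop-1-yn-1-yl}silane (not isolated) | C[Si](C)(C)C#CC[C@@H]1CO1 | intermediate
15 | (3R)-6-(trimethylsilyl)hex-1-en-5-yn-3-ol | C=C[C@@H](CC#C[Si](C)(C)C)O | intermediate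
16 | (3R)-hex-1-en-5-yn-3-ol | C=C[C@@H](CC#C)O | intermediate
17 | dimethylaluminium alkoxide of (3R,5E)-6-(dimethylalumanyl)-5-methylhexa-1,5-dien-3-ol (not isolated) | C=C[C@@H](C/C(C)=C/[Al](C)C)O[Al](C)C | intermediate
18 | (3R,5E)-6-iodo-5-methylhexa-1,5-dien-3-ol | C=C[C@@H](C/C(C)=C/I)O | intermediate
19 | triethyl phosphonoacetate | CCOC(=O)CP(=O)(OCC)OCC | starting material
20 | 5-bromo-2-methylpent-2-ene | CC(C)=CCCBr | starting material
21 | ethyl 2-(diethoxyphosphoryl)-6-methylhept-5-enoate (racemic) | CCOC(=O)C(CCC=C(C)C)P(=O)(OCC)OCC | intermediate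
22 | ethyl 6-methyl-2-methylidenehept-5-enoate | CCOC(=O)C(=C)CCC=C(C)C | intermediate
23 | 6-methyl-2-methylidenehept-5-enoic acid | OC(=O)C(=C)CCC=C(C)C | intermediate
24 | (3R,5E)-6-iodo-5-methylhexa-1,5-dien-3-yl 6-methyl-2-methylidenehept-5-enoate | C=C[C@@H](C/C(C)=C/I)OC(=O)C(=C)CCC=C(C)C | intermediate
25 | (5R)-5-[(2E)-3-iodo-2-methylprop-2-en-1-yl]-3-(4-methylpent-3-en-1-yl)furan-2(5H)-one | CC(C)=CCCC1=C[C@@H](C/C(C)=C/I)OC1=O | intermediate
26 | (2-{(2R)-2,8-dimethyl-6-[(triisopropylsilyl)oxy]-2H-chromen-2-yl}ethyl)zinc iodide (not isolated) | I[Zn]CC[C@]1(C)C=Cc2cc(O[Si](C(C)C)(C(C)C)C(C)C)cc(C)c2O1 | intermediate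
27 | (5R)-5-{(2E)-5-[(2R)-2,8-dimethyl-6-[(triisopropylsilyl)oxy]-2H-chromen-2-yl]-2-methylpent-2-en-1-yl}-3-(4-methylpent-3-en-1-yl)furan-2(5H)-one | CC(C)=CCCC1=C[C@@H](C/C(C)=C/CC[C@]2(C)C=Cc3cc(O[Si](C(C)C)(C(C)C)C(C)C)cc(C)c3O2)OC1=O | intermediate
28 | 2'-epi-tuberatolide B, (5R)-5-{(2E)-5-[(2R)-6-hydroxy-2,8-dimethyl-2H-chromen-2-yl]-2-methylpent-2-en-1-yl}-3-(4-methylpent-3-en-1-yl)furan-2(5H)-one | CC(C)=CCCC1=C[C@@H](C/C(C)=C/CC[C@]2(C)C=Cc3cc(O)cc(C)c3O2)OC1=O | target

**Step count and risks**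
Total: 17 steps. Longest linear sequence: 8 steps (steps 1–6, 16, 17; the butenolide branch through steps 7–10, 14–17 is equally long).

Steps most likely to fail:

1. Step 3. The dienamine may react through its α-carbon (oxa-Michael/aldol condensation to a chromene-3-carbaldehyde), the aldol adduct may dehydrate before ring closure, 4 may self-condense, or facial discrimination in the oxa-Michael step may be insufficient. The fallback sets out from 3 and comes back at 10. Wittig methylenation of 3 (Ph3PCH3Br, KOt-Bu, THF) gives 2-ethenyl-6-methyl-4-[(triisopropylsilyl)oxy]phenol F1. Palladium-catalysed asymmetric allylic etherification of F1 with racemic 2-methyl-2-vinyloxirane forms O1–C2 by dynamic kinetic asymmetric transformation through the π-allyl complex and gives the tertiary aryl ether (2S)-2-{2-ethenyl-6-methyl-4-[(triisopropylsilyl)oxy]phenoxy}-2-methylbut-3-en-1-ol F2; the conditions are Pd2(dba)3·CHCl3 and the enantiomer of N,N′-bis[2-(diphenylphosphino)benzoyl]cyclohexane-1,2-diamine that leads to the (S)-ether, in CH2Cl2 at rt. Ring-closing metathesis with the second-generation Grubbs catalyst forms C3=C4 and gives {(2S)-2,8-dimethyl-6-[(triisopropylsilyl)oxy]-2H-chromen-2-yl}methanol F3. Dess–Martin oxidation gives (2S)-2,8-dimethyl-6-[(triisopropylsilyl)oxy]-2H-chromene-2-carbaldehyde F4, and a second Wittig methylenation gives {[(2R)-2-ethenyl-2,8-dimethyl-2H-chromen-6-yl]oxy}tri(propan-2-yl)silane F5. Hydroboration of the monosubstituted alkene with 9-BBN gives the B-alkyl-9-borabicyclo[3.3.1]nonane F6, and iodinolysis (I2, NaOMe) gives 10.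

2. Step 16. Zinc insertion may be slow or the alkylzinc may be protonated, and the butenolide may suffer addition or loss of configuration at its γ-carbon during the coupling. The fallback sets out from 26 (made from 10 as in step 16) and 18 and comes back at 27; the lactone is built only after the fragments are joined. Organozinc 26 is coupled with the free alcohol 18 (Pd(OAc)2, SPhos, THF, rt, a catalyst system that tolerates hydroxyl groups) to give (3R,5E)-8-{(2R)-2,8-dimethyl-6-[(triisopropylsilyl)oxy]-2H-chromen-2-yl}-5-methylocta-1,5-dien-3-ol F7. Steglich esterification of F7 with acid 23 gives the 6-methyl-2-methylidenehept-5-enoate F8, and ring-closing metathesis of F8 with the second-generation Grubbs catalyst gives 27.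

3. Step 5. The C4 oxygen may alkylate intramolecularly at the activated primary carbon to give a bridged ether, or C4 may capture chloride without eliminating. The fallback sets out from 7 and comes back at 10. Selective silylation of the primary hydroxyl (t-BuMe2SiCl, imidazole, CH2Cl2, 0 °C) gives (2R,4S)-2-{2-[(tert-butyldimethylsilyl)oxy]ethyl}-2,8-dimethyl-6-[(triisopropylsilyl)oxy]-3,4-dihydro-2H-chromen-4-ol F9. Acid-catalysed dehydration of the benzylic alcohol (cat. p-TsOH, benzene, 50 °C) gives the chromene tert-butyl(2-{(2R)-2,8-dimethyl-6-[(triisopropylsilyl)oxy]-2H-chromen-2-yl}ethoxy)dimethylsilane F10. Cleavage of the alkyl silyl ether with PPTS in MeOH, which the aryl silyl ether survives, gives 2-{(2R)-2,8-dimethyl-6-[(triisopropylsilyl)oxy]-2H-chromen-2-yl}ethan-1-ol F11, and Appel iodination (I2, PPh3, imidazole) gives 10.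

**Further compounds**
F1 | step 3 | 2-ethenyl-6-methyl-4-[(triisopropylsilyl)oxy]phenol | C=Cc1cc(O[Si](C(C)C)(C(C)C)C(C)C)cc(C)c1O
F2 | step 3 | (2S)-2-{2-ethenyl-6-methyl-4-[(triisopropylsilyl)oxy]phenoxy}-2-methylbut-3-en-1-ol | OC[C@](C)(C=C)Oc1c(C)cc(O[Si](C(C)C)(C(C)C)C(C)C)cc1C=C
F3 | step 3 | {(2S)-2,8-dimethyl-6-[(triisopropylsilyl)oxy]-2H-chromen-2-yl}methanol | OC[C@]1(C)C=Cc2cc(O[Si](C(C)C)(C(C)C)C(C)C)cc(C)c2O1
F4 | step 3 | (2S)-2,8-dimethyl-6-[(triisopropylsilyl)oxy]-2H-chromene-2-carbaldehyde | O=C[C@]1(C)C=Cc2cc(O[Si](C(C)C)(C(C)C)C(C)C)cc(C)c2O1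
F5 | step 3 | {[(2R)-2-ethenyl-2,8-dimethyl-2H-chromen-6-yl]oxy}tri(propan-2-yl)silane | C=C[C@]1(C)C=Cc2cc(O[Si](C(C)C)(C(C)C)C(C)C)cc(C)c2O1
F6 | step 3 | 9-(2-{(2R)-2,8-dimethyl-6-[(triisopropylsilyl)oxy]-2H-chromen-2-yl}ethyl)-9-borabicyclo[3.3.1]nonane | C1CCC2CCCC1B2CC[C@]1(C)C=Cc2cc(O[Si](C(C)C)(C(C)C)C(C)C)cc(C)c2O1
F7 | step 16 | (3R,5E)-8-{(2R)-2,8-dimethyl-6-[(triisopropylsilyl)oxy]-2H-chromen-2-yl}-5-methylocta-1,5-dien-3-ol | C=C[C@@H](C/C(C)=C/CC[C@]1(C)C=Cc2cc(O[Si](C(C)C)(C(C)C)C(C)C)cc(C)c2O1)O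
F8 | step 16 | (3R,5E)-8-{(2R)-2,8-dimethyl-6-[(triisopropylsilyl)oxy]-2H-chromen-2-yl}-5-methylocta-1,5-dien-3-yl 6-methyl-2-methylidenehept-5-enoate | C=C[C@@H](C/C(C)=C/CC[C@]1(C)C=Cc2cc(O[Si](C(C)C)(C(C)C)C(C)C)cc(C)c2O1)OC(=O)C(=C)CCC=C(C)C
F9 | step 5 | (2R,4S)-2-{2-[(tert-butyldimethylsilyl)oxy]ethyl}-2,8-dimethyl-6-[(triisopropylsilyl)oxy]-3,4-dihydro-2H-chromen-4-ol | CC(C)(C)[Si](C)(C)OCC[C@]1(C)C[C@H](O)c2cc(O[Si](C(C)C)(C(C)C)C(C)C)cc(C)c2O1
F10 | step 5 | tert-butyl(2-{(2R)-2,8-dimethyl-6-[(triisopropylsilyl)oxy]-2H-chromen-2-yl}ethoxy)dimethylsilane | CC(C)(C)[Si](C)(C)OCC[C@]1(C)C=Cc2cc(O[Si](C(C)C)(C(C)C)C(C)C)cc(C)c2O1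
F11 | step 5 | 2-{(2R)-2,8-dimethyl-6-[(triisopropylsilyl)oxy]-2H-chromen-2-yl}ethan-1-ol | OCC[C@]1(C)C=Cc2cc(O[Si](C(C)C)(C(C)C)C(C)C)cc(C)c2O1
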